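## Retrosynthetic overview
1. Galbanic acid comes from the aldehyde by Pinnick oxidation. The coumarin ether comes from the neopentyl alcohol and umbelliferone by Mitsunobu coupling.
2. The CH2CH2CHO chain is a Claisen-derived CH2CHO plus one carbon (Wittig homologation). The Claisen rearrangement of a tertiary allylic alcohol sets the C-6 stereocentre and regenerates the tetrasubstituted isopropylidene.
3. That allylic alcohol comes from pulegone oxide by Wharton transposition. The C-5 quaternary centre comes from two α′-alkylations of (S)-pulegone (CH2O, then Me). Pulegone also supplies the ring and the CHMe stereocentre.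
4. No ring is formed. The cyclohexane comes from pulegone and the coumarin is an intact unit.

**Assumptions.**
- (S)-(−)-Pulegone is taken as commercially available (the target's CHMe centre is S). If it is not, it can be made from (S)-citronellal by ZnBr2 ene cyclisation, oxidation and isomerisation.
- Numbered compounds are substrates, intermediates and the coupling partner. Small reagents that add atoms are given with SMILES in each step.
- T4, T5 and T6 below mean ring CHMe, quaternary C and CH(chain). Relative configuration in the target: T4-Me and T5-CH2OAr are cis; T5-CH2OAr and the T6 chain are trans.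

## Route

**Step 1**
Reactants: 1 (S)-pulegone
Product: 2 6-(hydroxymethyl)-5-methyl-2-(propan-2-ylidene)cyclohexanone (5S; C-6 epimeric mixture)
Conditions: LDA, THF, −78 °C; then HCHO (monomeric), −78 → −40 °C
Reagents that add atoms: formaldehyde, C=O
Why: LDA forms the kinetic α′-enolate, which undergoes an aldol hydroxymethylation. The C-6 stereocentre is epimerisable and is erased in step 3.

**Step 2**
Reactants: 2
Product: 3 6-(TBS-oxymethyl) ketone
Conditions: TBSCl, imidazole, DMF, 25 °C
Reagents that add atoms: TBSCl, CC(C)(C)[Si](C)(C)Cl
Why: Silyl ether protection of the primary alcohol. TBS survives the later base, hydrazine and Claisen conditions and is removed at the aldehyde stage without reduction.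

**Step 3**
Reactants: 3
Product: 4 (5S,6R)-6-(TBS-oxymethyl)-5,6-dimethyl-2-(propan-2-ylidene)cyclohexanone
Conditions: LDA, THF, −78 °C; then MeI, DMPU, −78 → −20 °C
Reagents that add atoms: MeI, CI
Why: Enolate C-alkylation creates the quaternary centre (T5). In the tetrasubstituted enolate, A(1,2) strain makes the C5-Me pseudo-axial. Axial attack anti to it puts the new Me trans to the ring Me and CH2OTBS cis, as required. E1cB loss of TBSO⁻ is slow at low temperature.

**Step 4**
Reactants: 4
Product: 5 spiro-epoxy ketone (5,6 centres as in 4; 5-(TBSOCH2)-2,2,5,6-tetramethyl-1-oxaspiro[2.5]octan-4-one; epoxide diastereomers)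
Conditions: 30% H2O2, NaOH, MeOH, 0 °C
Reagents that add atoms: hydrogen peroxide, OO
Why: Weitz–Scheffer nucleophilic epoxidation of the β,β-disubstituted enone. The epoxide stereochemistry is irrelevant because it is destroyed in step 5.

**Step 5**
Reactants: 5
Product: 6 2-[3-(TBSOCH2)-3,4-dimethylcyclohex-1-en-1-yl]propan-2-ol
Conditions: N2H4·H2O, AcOH (cat.), MeOH, 0 → 50 °C
Reagents that add atoms: none (N2 and H2O are lost; only H is added)
Why: Wharton reaction. Hydrazone formation on the epoxy ketone triggers fragmentation to the allylic alcohol, with the alkene now at C1=C2 (T6=T1) and OH on CMe2. No new stereocentre is formed, and the T4 and T5 centres are untouched.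

**Step 6**
Reactants: 6
Product: 7 (2-aldehyde) [(T6 chain)CH2CHO], isopropylidene regenerated
Conditions: ethyl vinyl ether, Hg(OAc)2 (cat.), reflux; then PhMe, 160 °C, sealed tube
Reagents that add atoms: ethyl vinyl ether, C=COCC
Why: Claisen rearrangement via the vinyl ether. The pseudo-axial CH2OTBS blocks the top face, so the chair transition state delivers CH2CHO to T6 from the bottom face, trans to CH2OTBS. This sets T6, and the alkene shifts to form the tetrasubstituted C=CMe2.

**Step 7**
Reactants: 7
Product: 8 methyl enol ether, ring–CH2–CH=CH–OMe (E/Z)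
Conditions: [Ph3PCH2OMe]Cl, KOtBu, THF, 0 → 25 °C
Reagents that add atoms: (methoxymethyl)triphenylphosphonium chloride, COC[P+](c1ccccc1)(c1ccccc1)c1ccccc1.[Cl-]
Why: Wittig methoxymethylenation adds the third chain carbon. T6 is β to the aldehyde, so it cannot epimerise.

**Step 8**
Reactants: 8
Product: 9 homologated aldehyde, ring–CH2CH2CHO (TBS ether intact)
Conditions: 2 M HCl, THF, 25 °C
Reagents that add atoms: water, O
Why: Enol ether hydrolysis. The hindered neopentyl TBS ether and the tetrasubstituted alkene are stable to brief dilute acid.

**Step 9**
Reactants: 9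
Product: 10 hydroxy aldehyde
Conditions: HF·pyridine, THF/pyridine, 0 → 25 °C
Reagents that add atoms: none
Why: Fluoride desilylation under non-basic conditions tolerates the enolisable aldehyde.

**Step 10**
Reactants: 10; 11 umbelliferone (7-hydroxycoumarin)
Product: 12 coumarin ether aldehyde
Conditions: ADDP, PBu3, toluene, 25 → 60 °C
Reagents that add atoms: none (umbelliferone is the numbered reactant)
Why: Mitsunobu etherification. The acidic phenol (pKa ≈ 7.8) displaces the activated primary neopentyl oxygen. The carbon is CH2, so no stereochemistry is affected.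

**Step 11**
Reactants: 12
Product: 13 galbanic acid
Conditions: NaClO2, NaH2PO4, 2-methyl-2-butene, t-BuOH/H2O, 25 °C
Reagents that add atoms: sodium chlorite, [Na+].[O-]Cl=O
Why: Pinnick oxidation converts the aldehyde to the acid under mildly acidic conditions. The coumarin lactone (which would be at risk under saponification) and the tetrasubstituted alkene (protected by the scavenger) survive.

## Compound list
1 | (S)-(−)-pulegone | CC(C)=C1CC[C@H](C)CC1=O | starting material
2 | 6-(hydroxymethyl)pulegone (C-6 epimers) | CC(C)=C1CC[C@H](C)C(CO)C1=O | intermediate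
3 | TBS ether of 2 | CC(C)=C1CC[C@H](C)C(CO[Si](C)(C)C(C)(C)C)C1=O | intermediate
4 | (5S,6R)-6-(TBSOCH2)-5,6-dimethyl-2-isopropylidenecyclohexanone | CC(C)=C1CC[C@H](C)[C@](C)(CO[Si](C)(C)C(C)(C)C)C1=O | intermediate
5 | spiro-epoxy ketone from 4 | CC1(C)OC12CC[C@H](C)[C@](C)(CO[Si](C)(C)C(C)(C)C)C2=O | intermediate
6 | tertiary allylic alcohol (Wharton product) | CC(C)(O)C1=C[C@@](C)(CO[Si](C)(C)C(C)(C)C)[C@@H](C)CC1 | intermediate
7 | Claisen aldehyde | CC(C)=C1CC[C@H](C)[C@](C)(CO[Si](C)(C)C(C)(C)C)[C@H]1CC=O | intermediate
8 | methyl enol ether | CC(C)=C1CC[C@H](C)[C@](C)(CO[Si](C)(C)C(C)(C)C)[C@H]1CC=COC | intermediate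
9 | homologated aldehyde (TBS) | CC(C)=C1CC[C@H](C)[C@](C)(CO[Si](C)(C)C(C)(C)C)[C@H]1CCC=O | intermediate
10 | hydroxy aldehyde | CC(C)=C1CC[C@H](C)[C@](C)(CO)[C@H]1CCC=O | intermediate
11 | umbelliferone | O=c1ccc2ccc(O)cc2o1 | starting material (coupling partner)
12 | coumarin ether aldehyde | CC(C)=C1CC[C@H](C)[C@](C)(COc2ccc3ccc(=O)oc3c2)[C@H]1CCC=O | intermediate
13 | galbanic acid | CC(C)=C1CC[C@H](C)[C@](C)(COc2ccc3ccc(=O)oc3c2)[C@H]1CCC(=O)O | target

**Total steps:** 11. **Longest linear sequence:** 11, all from 1; umbelliferone (11) enters at step 10.

## Three steps most likely to fail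
1. **Step 3 (quaternary methylation).** The diastereoselectivity is predicted from A(1,2) strain rather than proven, and E1cB loss of TBSO⁻ is possible.
   - Fallback: reverse the order by methylating first (6-methylpulegone), then doing the HCHO aldol. Separate the C-6 diastereomers at the TBS-ether stage, or equilibrate them via the reversible aldol.
2. **Step 6 (Claisen).** A tertiary allylic alcohol, a vicinal quaternary centre and the facial selectivity all make this demanding.
   - Fallback: ionise alcohol 6 with a Lewis acid and trap the allyl cation with allyltrimethylsilane at T6. Then hydroborate the allyl group (9-BBN) and oxidise to the acid, which avoids the vinyl-ether route.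
3. **Step 10 (Mitsunobu on a neopentyl alcohol).** The neopentyl centre is hindered, and PBu3 may add to the aldehyde.
   - Fallback: make the neopentyl triflate (Tf2O, pyridine) and displace it with caesium umbelliferone in DMF.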